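**Retrosynthetic overview**
1. The B-ring phenol oxygen, the CH=CH unit and the ketone carbon of the target are O1, C4=C3 and C2 of a ring-opened coumarin (2H-chromen-2-one). The ketone–aryl bond (to the A-ring carbon ortho to an oxygen) is therefore cut to an ortho-lithiated resorcinol diether plus coumarin; the lactone is a temporary ring that hides the B-ring phenol and delivers the whole (E)-2-hydroxycinnamoyl unit.
2. The aryllithium comes from MOM-directed lithiation of (S)-2-lavandulyl-1,3-bis(methoxymethoxy)benzene, whose two open ortho positions are equivalent.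
3. That arene comes from a Negishi sp3–sp2 coupling of (R)-lavandulylzinc chloride with 2-iodo-1,3-bis(methoxymethoxy)benzene (from resorcinol).
4. (R)-Lavandulol comes from a deconjugative Evans α-prenylation of the dienolate of N-(3-methylbut-2-enoyl)-(R)-4-benzyloxazolidinone, the only stereocentre-setting event.
5. Ring order: no ring is built. Both benzene rings are bought, the pyranone ring of coumarin is opened in the key step, and removal of two MOM groups finishes the synthesis.

Key step: step 8

Remark on the chemistry: the single stereocentre of the target is S, which is the spatial arrangement of (R)-lavandulol. The descriptor changes only because CH2Ar ranks below isopropenyl, whereas CH2OH, CH2I and the acyl carbon rank above it.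

**Step 1**
Reactants: 1 (R)-4-benzyloxazolidin-2-one; 2 3-methylbut-2-enoyl chloride
Product: 4 (R)-4-benzyl-3-(3-methylbut-2-enoyl)oxazolidin-2-one, via N-lithio oxazolidinone 3 (not isolated)
Conditions: n-BuLi (1.0 equiv), THF, −78 °C; then 2, −78 → 0 °C
Reagents that add atoms: none
Why: N-acylation of a lithiated oxazolidinone with an acid chloride is the standard loading of an Evans auxiliary and creates no stereocentre.

**Step 2**
Reactants: 4 (R)-4-benzyl-3-(3-methylbut-2-enoyl)oxazolidin-2-one; 5 1-bromo-3-methylbut-2-ene (prenyl bromide)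
Product: 7 (R)-4-benzyl-3-[(2R)-5-methyl-2-(prop-1-en-2-yl)hex-4-enoyl]oxazolidin-2-one, via sodium dienolate 6 (not isolated)
Conditions: NaHMDS (1.1 equiv), THF, −78 °C; then 5, −78 → −40 °C
Reagents that add atoms: none
Why: γ-deprotonation of the s-cis enoyl imide should give the chelated (Z)-sodium dienolate, which is alkylated at the α-carbon (deconjugative Evans alkylation) on the face opposite the C4 benzyl group, setting the (R) α-centre that becomes the lavandulyl stereocentre.

**Step 3**
Reactants: 7 (R)-4-benzyl-3-[(2R)-5-methyl-2-(prop-1-en-2-yl)hex-4-enoyl]oxazolidin-2-one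
Product: 8 (R)-lavandulol, (2R)-5-methyl-2-(prop-1-en-2-yl)hex-4-en-1-ol
Conditions: LiBH4, H2O (1 equiv), Et2O, 0 °C
Reagents that add atoms: none
Why: reductive cleavage of the N-acyl oxazolidinone with the non-basic LiBH4 should give the primary alcohol and return the auxiliary without epimerising or conjugating the β,γ-unsaturated α-centre.

**Step 4**
Reactants: 8 (R)-lavandulol
Product: 9 (R)-lavandulyl iodide, (3R)-3-(iodomethyl)-2,6-dimethylhepta-1,5-diene
Conditions: I2, PPh3, imidazole, CH2Cl2, 0 °C → rt
Reagents that add atoms: iodine, II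
Why: Appel-type iodination converts the primary alcohol into the iodide by SN2 at the CH2 group, leaving the adjacent stereocentre and both alkenes untouched.

**Step 5**
Reactants: 10 resorcinol
Product: 11 1,3-bis(methoxymethoxy)benzene
Conditions: MOMCl (2.5 equiv), i-Pr2NEt, CH2Cl2, 0 °C → rt
Reagents that add atoms: chloromethyl methyl ether (MOMCl), COCCl
Why: double O-alkylation of the phenols installs MOM acetals that serve as protecting groups and as directing groups for both later lithiations.

**Step 6**
Reactants: 11 1,3-bis(methoxymethoxy)benzene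
Product: 13 2-iodo-1,3-bis(methoxymethoxy)benzene, via 2-lithio arene 12 (not isolated)
Conditions: n-BuLi, THF, 0 °C; then I2, −78 °C → rt
Reagents that add atoms: iodine, II
Why: directed ortho-metalation should occur at C2, where both MOM-oxy groups cooperate, and the aryllithium is trapped by iodine.

**Step 7**
Reactants: 9 (R)-lavandulyl iodide; 13 2-iodo-1,3-bis(methoxymethoxy)benzene
Product: 16 2-[(2S)-5-methyl-2-(prop-1-en-2-yl)hex-4-en-1-yl]-1,3-bis(methoxymethoxy)benzene, via lavandulyllithium 14 (not isolated), via lavandulylzinc chloride 15 (not isolated)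
Conditions: 9, t-BuLi (2.1 equiv), Et2O, −78 °C; ZnCl2 (THF), −78 °C → rt; then 13, Pd2(dba)3 (2 mol %), SPhos (8 mol %), THF, 50 °C
Reagents that add atoms: none
Why: lithium–iodine exchange at −78 °C (anionic, so no radical 1,2-vinyl shift), transmetalation to zinc and a Pd/SPhos Negishi coupling should join the primary alkyl group to the di-ortho-substituted aryl iodide, with the stereocentre β to the metal and not involved.

**Step 8**
Reactants: 16 2-[(2S)-5-methyl-2-(prop-1-en-2-yl)hex-4-en-1-yl]-1,3-bis(methoxymethoxy)benzene; 17 coumarin (2H-chromen-2-one)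
Product: 21 (E)-1-{2,4-bis(methoxymethoxy)-3-[(2S)-5-methyl-2-(prop-1-en-2-yl)hex-4-en-1-yl]phenyl}-3-(2-hydroxyphenyl)prop-2-en-1-one, via aryllithium 18 (not isolated), via lithium chromenolate 19 (not isolated), via Z-chalcone phenoxide 20 (not isolated)
Conditions: n-BuLi (1.1 equiv), TMEDA, THF, 0 °C; cannulated into 17 (1.5 equiv), THF, −78 → 0 °C; H2O/MeOH, K2CO3, rt; pH 6 buffer work-up
Reagents that add atoms: none
Why: MOM-directed ortho-lithiation at C4 (equivalent to C6) gives aryllithium 18, which adds 1,2 to the lactone carbonyl C2 of coumarin to give the chelated tetrahedral alkoxide 19; this collapses with loss of the ring phenoxide to the (Z)-enone phenoxide 20, and in K2CO3/MeOH the ortho-phenoxide donates through the C=C into the ketone (quinone-methide enolate form), which lowers the rotation barrier so that 20 relaxes to the more stable E-chalcone 21. The closest known reaction type is the addition of aryl Grignard or aryllithium reagents to coumarins on the way to 2-arylbenzopyrylium (flavylium) salts, together with the hemiketal → cis-chalcone → trans-chalcone equilibration of that family at neutral to basic pH. No ring is closed; the pyranone ring of coumarin is opened by C2–O1 cleavage, which unveils the B-ring phenol without a protecting group. No stereocentre is created; the only new stereochemical element is the C=C geometry, set thermodynamically as E, and the (S) side-chain centre should not be deprotonated under these conditions. The step needs ring rather than benzylic or allylic lithiation (secured by coordination of n-BuLi to the MOM acetal oxygens and a short time at 0 °C), 1,2- rather than 1,4-addition (hard aryllithium, −78 °C, no copper) and mono- rather than double addition (inverse addition into excess coumarin; the chelated intermediate 19 and then the phenoxide-conjugated 2,4-dialkoxyaryl ketone should both be poorer electrophiles than coumarin).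

**Step 9**
Reactants: 21 (E)-1-{2,4-bis(methoxymethoxy)-3-[(2S)-5-methyl-2-(prop-1-en-2-yl)hex-4-en-1-yl]phenyl}-3-(2-hydroxyphenyl)prop-2-en-1-one
Product: 22 (E)-1-{2,4-dihydroxy-3-[(2S)-5-methyl-2-(prop-1-en-2-yl)hex-4-en-1-yl]phenyl}-3-(2-hydroxyphenyl)prop-2-en-1-one
Conditions: HCl (cat., ca. 0.5 M), MeOH, rt → 40 °C, dark; pH 6 phosphate buffer work-up
Reagents that add atoms: none
Why: acid-catalysed acetal exchange with methanol should remove both MOM groups (the one ortho to the ketone first), as is usual for prenylated chalcones; the mild temperature, darkness and pH 6 work-up are chosen to preserve the lavandulyl alkenes and the E-chalcone form over the flavanone or flavylium forms.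

**Compound list**
1 | (R)-4-benzyloxazolidin-2-one | O=C1N[C@H](Cc2ccccc2)CO1 | starting material
2 | 3-methylbut-2-enoyl chloride | CC(C)=CC(=O)Cl | starting material
3 | N-lithio (R)-4-benzyloxazolidin-2-one | [Li]N1[C@H](Cc2ccccc2)COC1=O | intermediate
4 | (R)-4-benzyl-3-(3-methylbut-2-enoyl)oxazolidin-2-one | CC(C)=CC(=O)N1[C@H](Cc2ccccc2)COC1=O | intermediate
5 | 1-bromo-3-methylbut-2-ene (prenyl bromide) | CC(C)=CCBr | starting material
6 | sodium (Z)-dienolate of 4 | C=C(C)/C=C(\O[Na])N1[C@H](Cc2ccccc2)COC1=O | intermediate
7 | (R)-4-benzyl-3-[(2R)-5-methyl-2-(prop-1-en-2-yl)hex-4-enoyl]oxazolidin-2-one | C=C(C)[C@@H](CC=C(C)C)C(=O)N1[C@H](Cc2ccccc2)COC1=O | intermediate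
8 | (R)-lavandulol, (2R)-5-methyl-2-(prop-1-en-2-yl)hex-4-en-1-ol | C=C(C)[C@@H](CC=C(C)C)CO | intermediate
9 | (R)-lavandulyl iodide, (3R)-3-(iodomethyl)-2,6-dimethylhepta-1,5-diene | C=C(C)[C@@H](CC=C(C)C)CI | intermediate
10 | resorcinol | Oc1cccc(O)c1 | starting material
11 | 1,3-bis(methoxymethoxy)benzene | COCOc1cccc(OCOC)c1 | intermediate
12 | 2-lithio-1,3-bis(methoxymethoxy)benzene | COCOc1cccc(OCOC)c1[Li] | intermediate
13 | 2-iodo-1,3-bis(methoxymethoxy)benzene | COCOc1cccc(OCOC)c1I | intermediate
14 | lavandulyllithium (configuration as in 9) | C=C(C)[C@@H](CC=C(C)C)C[Li] | intermediate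
15 | lavandulylzinc chloride (configuration as in 9) | C=C(C)[C@@H](CC=C(C)C)C[Zn]Cl | intermediate
16 | 2-[(2S)-5-methyl-2-(prop-1-en-2-yl)hex-4-en-1-yl]-1,3-bis(methoxymethoxy)benzene | C=C(C)[C@@H](CC=C(C)C)Cc1c(OCOC)cccc1OCOC | intermediate
17 | coumarin (2H-chromen-2-one) | O=C1C=Cc2ccccc2O1 | starting material
18 | {2,4-bis(methoxymethoxy)-3-[(2S)-5-methyl-2-(prop-1-en-2-yl)hex-4-en-1-yl]phenyl}lithium | C=C(C)[C@@H](CC=C(C)C)Cc1c(OCOC)ccc([Li])c1OCOC | intermediate
19 | lithium 2-{2,4-bis(methoxymethoxy)-3-[(2S)-5-methyl-2-(prop-1-en-2-yl)hex-4-en-1-yl]phenyl}-2H-chromen-2-olate (both C2 epimers) | C=C(C)[C@@H](CC=C(C)C)Cc1c(OCOC)ccc(C2(O[Li])C=Cc3ccccc3O2)c1OCOC | intermediate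
20 | lithium phenoxide of the (Z)-isomer of 21 | C=C(C)[C@@H](CC=C(C)C)Cc1c(OCOC)ccc(C(=O)/C=C\c2ccccc2O[Li])c1OCOC | intermediate
21 | (E)-1-{2,4-bis(methoxymethoxy)-3-[(2S)-5-methyl-2-(prop-1-en-2-yl)hex-4-en-1-yl]phenyl}-3-(2-hydroxyphenyl)prop-2-en-1-one | C=C(C)[C@@H](CC=C(C)C)Cc1c(OCOC)ccc(C(=O)/C=C/c2ccccc2O)c1OCOC | intermediate
22 | (E)-1-{2,4-dihydroxy-3-[(2S)-5-methyl-2-(prop-1-en-2-yl)hex-4-en-1-yl]phenyl}-3-(2-hydroxyphenyl)prop-2-en-1-one | C=C(C)[C@@H](CC=C(C)C)Cc1c(O)ccc(C(=O)/C=C/c2ccccc2O)c1O | target

**Step count and risks**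
Total steps: 9. Longest linear sequence: 7 (steps 1, 2, 3, 4, 7, 8, 9).

Steps most likely to fail:

1. Step 8. The aryllithium may add a second time to the ring-opened ketone, add in conjugate fashion at C4 of coumarin, or lithiate the benzylic CH2 instead of the ring; the Z → E equilibration may also stall at the hemiketal/cis stage. Fallback: setting out from 16, the aryllithium 18 is generated as in step 8 and quenched with N-methoxy-N-methylacetamide (THF, −78 → 0 °C) to give the acetophenone 1-{2,4-bis(methoxymethoxy)-3-[(2S)-5-methyl-2-(prop-1-en-2-yl)hex-4-en-1-yl]phenyl}ethan-1-one F1. A Claisen–Schmidt condensation of F1 with salicylaldehyde (KOH, EtOH/H2O, rt) should then give the E-chalcone directly, and the route is rejoined at 21.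

2. Step 7. Transmetalation and reductive elimination at the di-ortho-substituted palladium centre may be slow, so that protodemetalation or β-hydride elimination with alkene migration in the alkyl group takes over. Fallback with reversed polarity and no palladium: setting out from 8, treatment with Tf2O and 2,6-lutidine (CH2Cl2, −78 °C) gives (R)-lavandulyl trifluoromethanesulfonate F2, used cold and crude. The 2-lithio arene 12 (made from 11 as in step 6) is alkylated with F2 in THF at −78 → −20 °C, where SN2 at the primary triflate should outpace elimination, and the route is rejoined at 16.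

3. Step 9. Under protic acid the phenol may add to the protonated isopropenyl group (chroman formation), the 2′-OH may close onto the enone (flavanone), or the enone may drift towards the cis/flavylium manifold. Fallback without protic acid: setting out from 21, TMSOTf and 2,2′-bipyridyl (MeCN, 0 °C → rt) should exchange both aryl MOM ethers for silyl ethers and silylate the free phenol, giving the tris(trimethylsilyl) ether F3. Neutral hydrolysis (H2O/THF, pH 7 buffer, rt) then releases the phenols, and the route is rejoined at 22.

**Further compounds**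
F1 | step 8 | 1-{2,4-bis(methoxymethoxy)-3-[(2S)-5-methyl-2-(prop-1-en-2-yl)hex-4-en-1-yl]phenyl}ethan-1-one | C=C(C)[C@@H](CC=C(C)C)Cc1c(OCOC)ccc(C(C)=O)c1OCOC
F2 | step 7 | (R)-lavandulyl trifluoromethanesulfonate, (2R)-5-methyl-2-(prop-1-en-2-yl)hex-4-en-1-yl trifluoromethanesulfonate | C=C(C)[C@@H](CC=C(C)C)COS(=O)(=O)C(F)(F)F
F3 | step 9 | (E)-1-{2,4-bis(trimethylsilyloxy)-3-[(2S)-5-methyl-2-(prop-1-en-2-yl)hex-4-en-1-yl]phenyl}-3-[2-(trimethylsilyloxy)phenyl]prop-2-en-1-one | C=C(C)[C@@H](CC=C(C)C)Cc1c(O[Si](C)(C)C)ccc(C(=O)/C=C/c2ccccc2O[Si](C)(C)C)c1O[Si](C)(C)C
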